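Late in dawn and dusk, target and starting material together fell short of the charge, by 11.0% and 5.00% at the last readings.

| flask | starting material | enzyme | remark | time |
|---|---|---|---|---|
| dawn | 20 mM | 2.9 µM (in portions, 3) | run made earlier; portions every 25 s |  |
| dusk | 20 mM | 2.1 µM (in portions, 3) | run made earlier; portions every 25 s |  |
| birch | 20 mM | 4.3 µM (in portions, 3) | the portions of enzyme follow each other after 25 s, the first at the start | 25 min |
| cedar | 30 mM | 4.3 µM (in portions, 3) | the portions of enzyme follow each other after 25 s, the first at the start | 25 min |
| larch | 40 mM | 4.3 µM (in portions, 3) | the portions of enzyme follow each other after 25 s, the first at the start | 25 min |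
| maple | 60 mM | 4.3 µM (in portions, 3) | the portions of enzyme follow each other after 25 s, the first at the start | 25 min |

- dawn (time / min: target / %, starting material / %): 1.33: 4, 97; 4.00: 12, 85; 8.00: 27, 71; 10.0: 28, 66; 15.0: 37, 52
- dusk (time / min: target / %, starting material / %): 1.33: 4, 96; 2.50: 6, 93; 4.00: 11, 88; 8.00: 18, 77; 15.0: 32, 63

(standard deviation of a reading: 1.5 percentage points)

- "hardly changes" means that all values lie within two and a half points (for a concentration: within two and a half percent of the largest)

1. amount of target at the end, in percent of the starting material charged for birch, cedar, larch, maple, in this order
2. the shape of the row from first to last (falls all the way / rises all the way / hardly changes / falls, then rises / rises, then falls)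

Early on that shortfall lay within the scatter, so I supposed, as a guess, that target is lost by meeting starting material. I took making to go with enzyme times a, the fraction of starting material left, and loss to go with starting concentration times a times p, the fraction of target. So a cancels from their ratio, and the shortfall comes to roughly L times p squared. Dawn's last readings gave L as 0.804 and dusk's as 0.488, both with the scatter of those readings. Brought to birch's enzyme and averaged, they gave 0.390. This is the loss number, target lost per target made with the whole charge standing as target, a selectivity factor. On my guess it grows in step with the starting concentration, so I put maple at 1.17.

One number was not enough: L divides what has reacted and does not say how much that is. For this I took first-order decay in enzyme times time. Dawn's last reading predicted 62.3% of starting material for dusk's last, against 63% read, and it gave me an estimate of 19.9% for birch at the end. I assumed that share for each flask, though no run varied the concentration. Solving p plus L p squared equal to the reacted share, I expected 64.1%, 59.4%, 55.8% and 50.4%, a falling row.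

The forecast gave 46% at each concentration, hardly changes, on the ground “If the enzyme stays unsaturated, percentages don't depend on concentration”.

The flasks gave 56.3%, 54.8%, 52.7% and 47.9%: falls all the way.

    starting material + enzyme → target + enzyme, rate k1*[starting material]^1.5*[enzyme]/(1 + ([starting material]/Kh1)^1.5) (0.0870 M, k = 2000 M⁻¹·⁵ s⁻¹)
    starting material + target → side product (k = 0.0200 M⁻¹ s⁻¹)

At 25.0 min, birch was making target 2.61 times faster than it used target up, and its target stood at 61.0% after 250 min. Side product holds two units of the charge, so its percentage is the shortfall. Side product over target squared came to 0.626 in birch at the end, above my 0.390, and to 1.79 in maple at the end, 2.86 times birch's value for a starting concentration 3.00 times as large.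

All runs are simulated with made-up constants; scatter was added.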